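Everything rests on cutting the dihydropyran ring of the chroman at O1–C2 and C3–C4. The feature exploited is that O1, C8a, C4a and C4 make up an ortho-quinone methide of the phloroglucinol ring, while C2 with its two methyl groups and C3 come from an isobutenyl boronate, the C3–B bond standing in for the later C3–OH. One catalytic asymmetric oxa-[4+2] cycloaddition thus forms both bonds, closes the ring and sets C3, the only stereocentre. Its precursor is a 2-hydroxybenzyl alcohol with methoxy para and a MOM ether ortho to the CH2OH group. MOM is chosen because it later steers lithiation to C6 and leaves in the final acid step.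

Key step: step 4

Remark on descriptors: C3 is R in the target, in the derived alcohol and in the boronate. Oxygen ranks above C2 and C4 and boron ranks below both, which is a cyclic shift of priorities, so oxidation with retention keeps the letter.

Assumption: the sense of induction of a BINOL phosphate in this untested cycloaddition cannot be predicted from a model. The two TRIP antipodes are equally available, and the first run shows which one gives the 3R series.

**Step 1**
Reactants: 1 2,4,6-trihydroxybenzaldehyde
Product: 2 2,6-dihydroxy-4-methoxybenzaldehyde
Conditions: Me2SO4 (1.0 equiv), K2CO3 (1.0 equiv), acetone, 0 °C to rt, Ar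
Reagents that add atoms: dimethyl sulfate, COS(=O)(=O)OC
Why: Williamson-type O-methylation under stoichiometric control: the 4-OH is the most acidic hydroxyl and the only one not hydrogen-bonded to the formyl oxygen, so one equivalent of base and of the hard methylating agent should take it first and avoid C-methylation.

**Step 2**
Reactants: 2 2,6-dihydroxy-4-methoxybenzaldehyde
Product: 3 2-hydroxy-4-methoxy-6-(methoxymethoxy)benzaldehyde
Conditions: MOMCl (1.05 equiv), K2CO3 (1.1 equiv), acetone, 0 °C to rt
Reagents that add atoms: chloromethyl methyl ether, COCCl
Why: Williamson etherification: the two hydroxyls are equivalent by symmetry, so either one leads to 3, and the hydroxyl left over becomes the sole hydrogen-bond partner of the formyl oxygen and is slow to react a second time.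

**Step 3**
Reactants: 3 2-hydroxy-4-methoxy-6-(methoxymethoxy)benzaldehyde
Product: 4 2-(hydroxymethyl)-5-methoxy-3-(methoxymethoxy)phenol
Conditions: NaBH4 (0.6 equiv), THF/MeOH, −10 °C, 20 min; pH 7 phosphate buffer; cold extraction, no chromatography, used the same day
Reagents that add atoms: none
Why: Borohydride 1,2-reduction of an aldehyde, which leaves the acetal and the ethers alone; low temperature, little excess hydride and a neutral work-up are meant to keep the electron-rich 2-hydroxybenzyl alcohol from ionising before it is wanted.

**Step 4**
Reactants: 4 2-(hydroxymethyl)-5-methoxy-3-(methoxymethoxy)phenol; 5 2-methylprop-1-enylboronic acid pinacol ester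
Product: 7 (3R)-7-methoxy-5-(methoxymethoxy)-2,2-dimethyl-3-(4,4,5,5-tetramethyl-1,3,2-dioxaborolan-2-yl)chroman, via ortho-quinone methide 6 (not isolated)
Conditions: TRIP [3,3'-bis(2,4,6-triisopropylphenyl)-BINOL hydrogen phosphate] (10 mol %, of the handedness that delivers (3R)-7), 5 (5 equiv), 5 Å MS, toluene, 0 °C, 4 in CH2Cl2 added by syringe pump over 8 h; Et3N quench; excess 5 recovered by distillation; deactivated silica
Reagents that add atoms: none
Why: Proposed new method: the phosphoric acid protonates the benzylic hydroxyl of 4, water departs with the push of the para methoxy group and the ortho oxygens, and the resulting methide 6 stays hydrogen-bonded through its carbonyl oxygen to the chiral phosphate; C4 (the CH2 terminus) then attacks the boron-bearing CH of 5, the developing positive charge sits on the fully substituted CMe2 carbon where the neighbouring C–B σ bond can support it by hyperconjugation, and O1 bonds to that carbon within the same, strongly asynchronous cycloaddition event. The nearest known reaction types are phosphoric-acid-catalysed [4+2] additions of in situ ortho-quinone methides to styrenes and enecarbamates and the uncatalysed thermal additions of phloroglucinol-derived methides to trisubstituted alkenes, so the new elements are the alkenyl boronate as 2π partner and a methide without a substituent on its terminus. The dihydropyran ring is closed by the intermolecular inverse-demand hetero-Diels–Alder reaction itself (4π: O1=C8a–C4a=C4; 2π: C3=C2), which in its stepwise limit is a six-membered ring closure of O1 onto the tertiary cation. C3 is set under catalyst control: the 2,4,6-triisopropylphenyl walls should screen one face of bound 6, and the bulky Bpin group should take the exo position away from the C5 MOM ether, so that only one enantioface of the alkene meets C4. Regiochemistry (O1 to C2) is secured by the preference for a tertiary over a secondary cation, formation of a single methide by the MOM cap on the second ortho oxygen, and retention of boron by the low Lewis acidity of the pinacol ester and the closeness of O1, which should make ring closure faster than deborylation. Slow addition of 4 into a large excess of 5 keeps 6 dilute, which should hold back its oligomerisation and the alkylation of the electron-rich arene rings, and a weak acid in a dry medium leaves the aryl MOM ether intact.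

**Step 5**
Reactants: 7 (3R)-7-methoxy-5-(methoxymethoxy)-2,2-dimethyl-3-(4,4,5,5-tetramethyl-1,3,2-dioxaborolan-2-yl)chroman
Product: 8 (3R)-7-methoxy-5-(methoxymethoxy)-2,2-dimethylchroman-3-ol
Conditions: NaBO3·4H2O (4 equiv), THF/H2O, 0 °C to rt
Reagents that add atoms: sodium perborate, [Na+].[O-]OB=O
Why: Oxidative C–B cleavage as in a hydroboration work-up: peroxide adds to boron and C3 shifts from boron to oxygen with retention, so (3R)-7 gives (3R)-8, and the mildly basic perborate should keep this 1,2-shift faster than β-elimination of the C2 aryloxide.

**Step 6**
Reactants: 8 (3R)-7-methoxy-5-(methoxymethoxy)-2,2-dimethylchroman-3-ol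
Product: 10 1-[(3R)-3-hydroxy-7-methoxy-5-(methoxymethoxy)-2,2-dimethylchroman-6-yl]ethanone, via C6-lithiated lithium alkoxide 9 (not isolated)
Conditions: n-BuLi (2.4 equiv), TMEDA (2.4 equiv), THF, −20 to 0 °C; then MeC(O)N(OMe)Me (3 equiv), −78 to 0 °C; H2O
Reagents that add atoms: N-methoxy-N-methylacetamide, CC(=O)N(C)OC
Why: Directed ortho-metalation followed by Weinreb ketone synthesis: the first equivalent of base makes the inert C3 alkoxide, the second should remove H6, which lies between the chelating MOM ether (its arm is pushed towards C6 by the C4 methylene) and the methoxy group, and the chelated tetrahedral adduct stops at the ketone without touching C3.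

**Step 7**
Reactants: 11 4-hydroxybenzaldehyde
Product: 12 4-(methoxymethoxy)benzaldehyde
Conditions: MOMCl (1.2 equiv), K2CO3 (1.5 equiv), acetone, rt
Reagents that add atoms: chloromethyl methyl ether, COCCl
Why: Williamson etherification of an acidic para-formyl phenol, which removes the phenoxide that would otherwise deactivate the aldehyde in the aldol step.

**Step 8**
Reactants: 10 1-[(3R)-3-hydroxy-7-methoxy-5-(methoxymethoxy)-2,2-dimethylchroman-6-yl]ethanone; 12 4-(methoxymethoxy)benzaldehyde
Product: 13 (E)-1-[(3R)-3-hydroxy-7-methoxy-5-(methoxymethoxy)-2,2-dimethylchroman-6-yl]-3-[4-(methoxymethoxy)phenyl]prop-2-en-1-one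
Conditions: KOH (10 equiv), EtOH, rt, 24–48 h
Reagents that add atoms: none
Why: Claisen–Schmidt condensation (crossed aldol, E1cB dehydration): the methyl ketone is the only enolisable partner, the conjugated E-alkene is the thermodynamic outcome, and with the C5 oxygen masked the chalcone cannot close to a flavanone in base, while the free C3 alcohol is a bystander.

**Step 9**
Reactants: 13 (E)-1-[(3R)-3-hydroxy-7-methoxy-5-(methoxymethoxy)-2,2-dimethylchroman-6-yl]-3-[4-(methoxymethoxy)phenyl]prop-2-en-1-one
Product: 14 (E)-1-[(3R)-3,5-dihydroxy-7-methoxy-2,2-dimethylchroman-6-yl]-3-(4-hydroxyphenyl)prop-2-en-1-one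
Conditions: HCl (ca. 1 M), MeOH, rt
Reagents that add atoms: none
Why: Acid-catalysed acetal exchange removes both aryl MOM ethers under conditions that are standard for 2'-hydroxy-6'-methoxychalcones, and a short exposure at room temperature should leave the enone geometry, the tertiary aryl ether and the C3 carbinol untouched and limit acid-induced flavanone closure.

**Compound list**
1 | 2,4,6-trihydroxybenzaldehyde | O=Cc1c(O)cc(O)cc1O | starting material
2 | 2,6-dihydroxy-4-methoxybenzaldehyde | COc1cc(O)c(C=O)c(O)c1 | intermediate
3 | 2-hydroxy-4-methoxy-6-(methoxymethoxy)benzaldehyde | COCOc1cc(OC)cc(O)c1C=O | intermediate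
4 | 2-(hydroxymethyl)-5-methoxy-3-(methoxymethoxy)phenol | COCOc1cc(OC)cc(O)c1CO | intermediate
5 | 2-methylprop-1-enylboronic acid pinacol ester | CC(C)=CB1OC(C)(C)C(C)(C)O1 | starting material
6 | 3-methoxy-5-(methoxymethoxy)-6-methylidenecyclohexa-2,4-dien-1-one (ortho-quinone methide, not isolated) | C=C1C(=O)C=C(OC)C=C1OCOC | intermediate
7 | (3R)-7-methoxy-5-(methoxymethoxy)-2,2-dimethyl-3-(4,4,5,5-tetramethyl-1,3,2-dioxaborolan-2-yl)chroman | COCOc1cc(OC)cc2c1C[C@@H](B3OC(C)(C)C(C)(C)O3)C(C)(C)O2 | intermediate
8 | (3R)-7-methoxy-5-(methoxymethoxy)-2,2-dimethylchroman-3-ol | COCOc1cc(OC)cc2c1C[C@@H](O)C(C)(C)O2 | intermediate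
9 | lithium (3R)-6-lithio-7-methoxy-5-(methoxymethoxy)-2,2-dimethylchroman-3-olate (not isolated) | [Li]c1c(OC)cc2c(c1OCOC)C[C@@H](O[Li])C(C)(C)O2 | intermediate
10 | 1-[(3R)-3-hydroxy-7-methoxy-5-(methoxymethoxy)-2,2-dimethylchroman-6-yl]ethanone | CC(=O)c1c(OC)cc2c(c1OCOC)C[C@@H](O)C(C)(C)O2 | intermediate
11 | 4-hydroxybenzaldehyde | O=Cc1ccc(O)cc1 | starting material
12 | 4-(methoxymethoxy)benzaldehyde | COCOc1ccc(C=O)cc1 | intermediate
13 | (E)-1-[(3R)-3-hydroxy-7-methoxy-5-(methoxymethoxy)-2,2-dimethylchroman-6-yl]-3-[4-(methoxymethoxy)phenyl]prop-2-en-1-one | COCOc1ccc(/C=C/C(=O)c2c(OC)cc3c(c2OCOC)C[C@@H](O)C(C)(C)O3)cc1 | intermediate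
14 | (E)-1-[(3R)-3,5-dihydroxy-7-methoxy-2,2-dimethylchroman-6-yl]-3-(4-hydroxyphenyl)prop-2-en-1-one | COc1cc2c(c(O)c1C(=O)/C=C/c1ccc(O)cc1)C[C@@H](O)C(C)(C)O2 | target

Total step count: 9. Longest linear sequence: 8 (steps 1–6, 8 and 9, from 1 to 14).

**Steps most likely to fail**

**Step 4.**
- The alkenyl boronate may be too weak a nucleophile, so that the methide oligomerises or alkylates the electron-rich arene rings.
- Boron may be lost after C–C bond formation, or after acid-induced reopening of the β-aryloxy boronate, which amounts to net prenylation.
- Discrimination between the faces and between the exo and endo orientations may be poor.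

The fallback uses known chemistry, sets out from 3 and comes back at 8. Aldehyde 3 is treated with 2-methylprop-1-enylmagnesium bromide (THF, 0 °C) to give 2-(1-hydroxy-3-methylbut-2-en-1-yl)-5-methoxy-3-(methoxymethoxy)phenol F1. On gentle warming with PPTS this loses water and closes by oxa-6π electrocyclisation to 7-methoxy-5-(methoxymethoxy)-2,2-dimethyl-2H-chromene F2. Jacobsen–Katsuki epoxidation follows, with (R,R)-Mn(salen)Cl, mCPBA and NMO in CH2Cl2 at −78 °C. 2,2-Dimethylchromenes are the model substrate class for this reaction. By analogy with the simple chromenes it should give (3R,4R)-3,4-epoxy-7-methoxy-5-(methoxymethoxy)-2,2-dimethylchroman F3. The crude epoxide is opened with LiAlH4 in THF at the benzylic and less hindered C4. The C3–O bond is not touched, and this delivers 8.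

**Step 6.**
- Metalation may compete at C8, between the methoxy group and the ring oxygen.
- Metalation of the alkoxide aggregate may be incomplete.
- A proton may pass from the methyl group of the amide to the hindered aryllithium.

The fallback replaces metalation by chelation-controlled acylation of the free phenol, sets out from 8 and comes back at 13. HCl in MeOH removes the MOM group to give (3R)-7-methoxy-2,2-dimethylchroman-3,5-diol F4. Ac2O and BF3·OEt2 (0 °C to rt) acetylate both hydroxyls. They then drive a Fries shift of the aryl acetate to C6, the only free ortho position, where the ketone is held as its boron chelate. This gives (3R)-6-acetyl-5-hydroxy-7-methoxy-2,2-dimethylchroman-3-yl acetate F5. MOMCl and i-Pr2NEt in CH2Cl2 then give (3R)-6-acetyl-7-methoxy-5-(methoxymethoxy)-2,2-dimethylchroman-3-yl acetate F6. F6 is taken into the conditions of step 8, where hydroxide also saponifies the 3-acetate, so that the route is rejoined at 13.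

**Step 3.**
- The methide may form too early in the basic borohydride medium, which would lead to over-reduction of the benzylic position.
- The free alcohol may self-condense during concentration and storage.

The fallback stores the methide as a benzylic ether instead of the alcohol, sets out from 3 and comes back at 7. Compound 3 is reduced with NaBH4 in MeOH at 0 °C and the remaining hydride is destroyed with acetone. The solution is then brought to about pH 5 with AcOH, so that the alcohol is solvolysed in the same flask to 5-methoxy-3-(methoxymethoxy)-2-(methoxymethyl)phenol F7. This ether can be chromatographed and kept. Under the conditions of step 4 it loses methanol, which the 5 Å sieves take up. That gives the same methide 6 and hence 7. 2-Hydroxybenzyl ethers are established acid-triggered methide precursors.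

**Further compounds**
F1 | step 4 | 2-(1-hydroxy-3-methylbut-2-en-1-yl)-5-methoxy-3-(methoxymethoxy)phenol (racemic) | COCOc1cc(OC)cc(O)c1C(O)C=C(C)C
F2 | step 4 | 7-methoxy-5-(methoxymethoxy)-2,2-dimethyl-2H-chromene | COCOc1cc(OC)cc2c1C=CC(C)(C)O2
F3 | step 4 | (3R,4R)-3,4-epoxy-7-methoxy-5-(methoxymethoxy)-2,2-dimethylchroman | COCOc1cc(OC)cc2c1[C@H]1O[C@H]1C(C)(C)O2
F4 | step 6 | (3R)-7-methoxy-2,2-dimethylchroman-3,5-diol | Oc1cc(OC)cc2c1C[C@@H](O)C(C)(C)O2
F5 | step 6 | (3R)-6-acetyl-5-hydroxy-7-methoxy-2,2-dimethylchroman-3-yl acetate | CC(=O)c1c(OC)cc2c(c1O)C[C@@H](OC(C)=O)C(C)(C)O2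
F6 | step 6 | (3R)-6-acetyl-7-methoxy-5-(methoxymethoxy)-2,2-dimethylchroman-3-yl acetate | CC(=O)c1c(OC)cc2c(c1OCOC)C[C@@H](OC(C)=O)C(C)(C)O2
F7 | step 3 | 5-methoxy-3-(methoxymethoxy)-2-(methoxymethyl)phenol | COCOc1cc(OC)cc(O)c1COC
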